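**Retrosynthetic overview**

1. The target is a 6,7-seco-ent-kaurane spirolactone. Ent-kaurane numbering is used throughout: ring A = C1–C5/C10, lactone C7(=O)–O–C20, aldehyde C6, bicyclo[3.2.1]octane C8–C16. The last operations are C2–C3 dehydrogenation, desilylation and a hydroxyl-directed C16–C17 epoxidation.
2. Key disconnection: C10–C5 (Michael addition of the C1 enolate to a C5=C6 nitroalkene, CH2NO2 becoming the C6 aldehyde by a Nef reaction) together with O–C20 (oxa-Michael addition). Spirolactone and ring A thus arise in one operation from a bicyclo[3.2.1]octane carboxylate that carries a 2-acylallyl unit C20H2=C10–C1(=O)– on C9.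
3. Enabling feature: the spiro atom C10 is the α-carbon of the C1 ketone, the lactone oxygen sits on C20 β to that ketone (O–C20–C10–C1=O), and C6 is 1,4 to C1 across C10–C5. Lactone and ring A share only C10, so one enolate, made by conjugate addition of the C7 carboxylate, can close both.
4. The precursor comes from an acyl Stille coupling of a C10 vinylstannane (C9 carboxyl → methyl ketone → enol triflate) with a nitroalkenoyl chloride (isobutyraldehyde, tert-butyl acrylate, nitromethane). The C15 hydroxyl is set before that by allylic oxidation and Luche reduction.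
5. Ring order: ring C is bought (meso anhydride, desymmetrised: C8/C9), ring D by vinyl radical cyclisation (C13), then in the key step the lactone and, last, ring A (C10, C5).

Key step: step 17

Assumption: quinidine is taken to deliver the (1R,2S) half-ester 3; its pseudo-enantiomer quinine gives the antipode, so the alkaloid is simply exchanged if the sense is the opposite.

**Route**

Step 1
Reactants: 1 cis-cyclohex-4-ene-1,2-dicarboxylic anhydride (meso); 2 2-(trimethylsilyl)ethanol
Product: 3 (1R,2S)-2-{[2-(trimethylsilyl)ethoxy]carbonyl}cyclohex-4-ene-1-carboxylic acid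
Conditions: quinidine (1.1 equiv), toluene, −55 °C; aq. HCl work-up (alkaloid recovered)
Reagents that add atoms: none
Why: Cinchona alkaloid-mediated desymmetrising alcoholysis of a meso anhydride: the alkaloid acts as chiral general base and selects one of the enantiotopic carbonyl groups, which sets C8 and C9.

Step 2
Reactants: 3 half-ester; 4 2,3-dibromopropene
Product: 5 (1R,6R)-6-(2-bromoprop-2-en-1-yl)-6-{[2-(trimethylsilyl)ethoxy]carbonyl}cyclohex-3-ene-1-carboxylic acid
Conditions: LDA (2.2 equiv), THF, −78 → −30 °C; then 4, −78 °C → rt; aq. HCl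
Reagents that add atoms: none
Why: Alkylation of the carboxylate/ester-enolate dianion: only the ester α-position (C8) is enolised and the allylic bromide enters anti to the neighbouring carboxylate, which sets the quaternary C8 with the ester cis to the C9 carboxyl.

Step 3
Reactants: 5 bromoallyl acid
Product: 6 bicyclo[3.2.1]octane acid (C8 silylethyl ester, C9 CO2H anti to the C15–C16 bridge, 16-methylene)
Conditions: Bu3SnH (1.5 equiv), AIBN (cat.), benzene, 80 °C
Reagents that add atoms: none
Why: 5-exo-trig vinyl radical cyclisation (tin hydride method) onto the ring alkene closes ring D; the tether reaches C13 only on the face it is attached to, so C13 follows from C8, and a high stannane concentration should trap the C12 radical before rearrangement to the bicyclo[2.2.2]octane.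

Step 4
Reactants: 6 bicyclic acid; 7 N,O-dimethylhydroxylamine hydrochloride
Product: 8 Weinreb amide of 6
Conditions: 1,1'-carbonyldiimidazole, CH2Cl2, rt; then 7, rt
Reagents that add atoms: none
Why: Weinreb amide formation through the acyl imidazolide, under conditions too weakly basic to epimerise C9.

Step 5
Reactants: 8 Weinreb amide
Product: 10 15-oxo-16-methylene enone, via allylic alcohol 9 (not isolated)
Conditions: SeO2 (0.5 equiv), t-BuOOH, CH2Cl2, rt; then Dess–Martin periodinane, NaHCO3, CH2Cl2, rt
Reagents that add atoms: tert-butyl hydroperoxide CC(C)(C)OO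
Why: Selenium dioxide ene reaction/[2,3]-shift hydroxylates C15, the only allylic CH2 (the other allylic carbon is the bridgehead C13), and Dess–Martin oxidation converges the crude alcohol on the enone, so the C15 configuration formed here does not matter.

Step 6
Reactants: 10 enone
Product: 11 15-hydroxy-16-ene with OH on the face towards C11 (target configuration at C15)
Conditions: NaBH4, CeCl3·7H2O, MeOH, −78 °C
Reagents that add atoms: none
Why: Luche 1,2-reduction: hydride should reach C15 from the face of the one-carbon bridge (C14), the other face being screened by the axial hydrogen on C11, which places the hydroxyl on the face towards C11.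

Step 7
Reactants: 11 allylic alcohol
Product: 12 triisopropylsilyl ether of 11
Conditions: TIPSOTf, 2,6-lutidine, CH2Cl2, 0 °C → rt
Reagents that add atoms: triisopropylsilyl trifluoromethanesulfonate CC(C)[Si](OS(=O)(=O)C(F)(F)F)(C(C)C)C(C)C
Why: Silyl ether formation with a silyl triflate; the bulky group is chosen to outlast the fluoride of step 17 and blocks retro-aldol cleavage of the β-hydroxy ester.

Step 8
Reactants: 12 Weinreb amide silyl ether
Product: 13 methyl ketone (C9 acetyl, C8 silylethyl ester, 15-OTIPS, 16-methylene)
Conditions: MeMgBr (3 equiv), THF, 0 °C; aq. NH4Cl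
Reagents that add atoms: methylmagnesium bromide C[Mg]Br
Why: Weinreb ketone synthesis: the chelated tetrahedral intermediate stops at the ketone and protects C9 from enolisation, while the ester on the quaternary bridgehead C8 is too hindered to react.

Step 9
Reactants: 13 methyl ketone
Product: 14 enol triflate (1-(trifluoromethanesulfonyloxy)vinyl group on C9)
Conditions: KHMDS, THF, −78 °C; PhNTf2, −78 °C
Reagents that add atoms: N-phenylbis(trifluoromethanesulfonimide) O=S(=O)(N(c1ccccc1)S(=O)(=O)C(F)(F)F)C(F)(F)F
Why: Kinetic deprotonation of the methyl group (the hindered tertiary C9–H is left alone) and O-triflation of the enolate, which turns the former carboxyl carbon into the sp2 carbon C10 with C20 as its CH2 terminus.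

Step 10
Reactants: 14 enol triflate
Product: 15 vinylstannane (1-(trimethylstannyl)vinyl group on C9)
Conditions: Me3SnSnMe3, Pd(PPh3)4 (5 mol %), LiCl, THF, 65 °C
Reagents that add atoms: hexamethylditin C[Sn](C)(C)[Sn](C)(C)C
Why: Palladium-catalysed stannylation of an enol triflate (oxidative addition, transmetalation with the distannane, reductive elimination).

Step 11
Reactants: 16 isobutyraldehyde; 17 tert-butyl acrylate
Product: 19 tert-butyl 4,4-dimethyl-5-oxopentanoate, via enamine 18 (not isolated)
Conditions: pyrrolidine, toluene, reflux with water removal; then 17, MeCN, reflux; then aq. AcOH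
Reagents that add atoms: none
Why: Stork enamine Michael addition: the aldehyde has a single α-hydrogen, so one alkylation gives the quaternary C4 with both methyl groups.

Step 12
Reactants: 19 aldehyde ester; 20 nitromethane
Product: 21 tert-butyl 5-hydroxy-4,4-dimethyl-6-nitrohexanoate (racemic)
Conditions: t-BuOK (10 mol %), THF/t-BuOH, 0 °C
Reagents that add atoms: none
Why: Henry (nitroaldol) reaction on a non-enolisable aldehyde; the carbinol stereocentre is removed in the next step.

Step 13
Reactants: 21 nitro aldol
Product: 22 tert-butyl (E)-4,4-dimethyl-6-nitrohex-5-enoate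
Conditions: MsCl, Et3N, CH2Cl2, −20 → 0 °C
Reagents that add atoms: none
Why: Mesylation and E1cB elimination give the (E)-nitroalkene, which cannot deconjugate because C4 is quaternary.

Step 14
Reactants: 22 nitroalkene ester
Product: 23 (E)-4,4-dimethyl-6-nitrohex-5-enoic acid
Conditions: CF3CO2H, CH2Cl2, 0 °C → rt
Reagents that add atoms: none
Why: Acidolysis of the tert-butyl ester (loss of isobutene), conditions under which the nitroalkene is stable.

Step 15
Reactants: 23 nitroalkenoic acid
Product: 24 (E)-4,4-dimethyl-6-nitrohex-5-enoyl chloride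
Conditions: (COCl)2, DMF (cat.), CH2Cl2, 0 °C → rt; used crude
Reagents that add atoms: oxalyl chloride O=C(Cl)C(=O)Cl
Why: Acid chloride formation through the Vilsmeier-type chloroiminium intermediate under non-basic conditions.

Step 16
Reactants: 15 vinylstannane; 24 acid chloride
Product: 25 cascade precursor (C9 carries CH2=C(C10)–C(=O)–CH2CH2–C(CH3)2–CH=CH–NO2; C8 silylethyl ester; 15-OTIPS; 16-methylene)
Conditions: Pd2(dba)3 (2.5 mol %), tri(2-furyl)phosphine (10 mol %), CuI (10 mol %), THF, 45 °C
Reagents that add atoms: none
Why: Migita–Kosugi–Stille acylation of a vinylstannane with an acid chloride: the neutral conditions tolerate nitroalkene, ester and silyl ether and deliver the 2-acylallyl unit.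

Step 17
Reactants: 25 cascade precursor
Product: 29 spirolactone keto aldehyde (1-oxo, 6-al, ring A saturated at C2–C3, 15-OTIPS, 16-ene), via carboxylate 26 (not isolated), via lactone enolate 27 (not isolated), via nitronate 28 (not isolated)
Conditions: Bu4NF (1.5 equiv), 4 Å MS, THF (0.005 M), −20 °C → rt; then poured into aq. TiCl3/NH4OAc (pH 5–6), 0 °C → rt
Reagents that add atoms: water O
Why: Proposed new method: fluoride cleaves the 2-(trimethylsilyl)ethyl ester (Me3SiF and ethene leave), the free carboxylate adds to the CH2 terminus C20 of the 2-acylallyl unit, which closes the δ-lactone and unveils the C1 enolate at C10, that enolate adds to C5 of the tethered nitroalkene and closes ring A, and buffered TiCl3 converts the nitronate into the C6 aldehyde (Nef reaction). Closest known reaction types are Michael-initiated ring closures (domino oxa-Michael/Michael additions of O-nucleophiles), the intramolecular ketone enolate–nitroalkene Michael addition and fluoride unmasking of silylethyl esters; not shown before is a carboxylate as the initiating nucleophile, so that lactone and carbocycle form in one operation. The lactone closes first by a reversible 6-endo-trig oxa-Michael addition (its reverse is the β-elimination that any C10 enolate of this β-acyloxy ketone undergoes, which is why the enolate is made this way and not by deprotonation), and ring A closes last by an irreversible 6-(enolendo)-exo-trig Michael addition, after which C10 is quaternary and the lactone can no longer open. C10 is set by the substrate: the exocyclic enolate of the lactone cis-fused to ring C should be attacked on its convex face, because the other face lies under ring C next to the axial hydrogens on C12 and C14, and this leaves C1 below ring C and C5 outside as in the target. C5 is set in a chair-like transition state in which C20 (smaller than C9) is axial opposite the axial C4 methyl and the nitrovinyl group is equatorial, antiperiplanar to the enolate double bond and away from C11, which places C6 cis to C20. Needed are fluoride attack at the unhindered Me3Si of the ester and not at the hindered secondary TIPS ether, carboxylate attack at the unsubstituted C20 terminus, and no base-induced double-bond migration; the first two follow from steric accessibility, the nitroalkene has no γ-hydrogen (C4 is quaternary), and C9–H lies near the enone plane (allylic 1,3-strain) and is poorly aligned for γ-deprotonation.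

Step 18
Reactants: 29 keto aldehyde
Product: 30 2-en-1-one (ring A enone, 6-al, 15-OTIPS, 16-ene)
Conditions: IBX (2.5 equiv), 4-methoxypyridine N-oxide (2.5 equiv), DMSO, 25–40 °C
Reagents that add atoms: none
Why: IBX dehydrogenation of a ketone: only C2 can enolise because C10 is quaternary, and the aldehyde cannot be dehydrogenated because both carbons next to C5 (C4, C10) are quaternary, so only the C2=C3 bond should form.

Step 19
Reactants: 30 enone silyl ether
Product: 31 15-hydroxy-16-ene (all of the target except the epoxide)
Conditions: HF·pyridine, pyridine, THF, 0 °C → rt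
Reagents that add atoms: none
Why: Fluoride cleavage of the silyl ether in a weakly acidic medium, which avoids enolisation at C5 and retro-aldol opening of the β-hydroxy lactone.

Step 20
Reactants: 31 allylic alcohol
Product: 32 target compound
Conditions: VO(acac)2 (5 mol %), t-BuOOH (1.5 equiv), CH2Cl2, 0 °C
Reagents that add atoms: tert-butyl hydroperoxide CC(C)(C)OO
Why: Vanadium-catalysed hydroxyl-directed epoxidation of the allylic alcohol: the vanadate ester of the 15-OH delivers oxygen to C16=C17 on the same, more hindered face, which sets C16; the electron-poor enone is inert and the hindered aldehyde should survive the short reaction.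

**Compound list**

1 | cis-cyclohex-4-ene-1,2-dicarboxylic anhydride (meso) | O=C2[C@@H]1CC=CC[C@@H]1C(=O)O2 | starting material
2 | 2-(trimethylsilyl)ethanol | C[Si](C)(C)CCO | starting material
3 | (1R,2S)-2-{[2-(trimethylsilyl)ethoxy]carbonyl}cyclohex-4-ene-1-carboxylic acid | OC(=O)[C@@H]1CC=CC[C@@H]1C(=O)OCC[Si](C)(C)C | intermediate
4 | 2,3-dibromopropene | BrCC(Br)=C | starting material
5 | (1R,6R)-6-(2-bromoprop-2-en-1-yl)-6-{[2-(trimethylsilyl)ethoxy]carbonyl}cyclohex-3-ene-1-carboxylic acid (bromoallyl trans to CO2H) | OC(=O)[C@@H]1CC=CC[C@@]1(C(=O)OCC[Si](C)(C)C)CC(Br)=C | intermediate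
6 | 16-methylene bicyclo[3.2.1]octane acid (C8 silylethyl ester, C9 CO2H anti to the C15–C16 bridge) | OC(=O)[C@@H]1CC[C@@H]2C[C@@]1(C(=O)OCC[Si](C)(C)C)CC2=C | intermediate
7 | N,O-dimethylhydroxylamine hydrochloride | Cl.CNOC | starting material
8 | Weinreb amide of 6 | CON(C)C(=O)[C@@H]1CC[C@@H]2C[C@@]1(C(=O)OCC[Si](C)(C)C)CC2=C | intermediate
9 | 15-hydroxy derivative of 8, OH on the face towards C14 | CON(C)C(=O)[C@@H]1CC[C@@H]2C[C@@]1(C(=O)OCC[Si](C)(C)C)[C@@H](O)C2=C | intermediate
10 | 15-oxo-16-methylene enone | CON(C)C(=O)[C@@H]1CC[C@@H]2C[C@@]1(C(=O)OCC[Si](C)(C)C)C(=O)C2=C | intermediate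
11 | 15-hydroxy-16-ene, OH on the face towards C11 | CON(C)C(=O)[C@@H]1CC[C@@H]2C[C@@]1(C(=O)OCC[Si](C)(C)C)[C@H](O)C2=C | intermediate
12 | triisopropylsilyl ether of 11 | CON(C)C(=O)[C@@H]1CC[C@@H]2C[C@@]1(C(=O)OCC[Si](C)(C)C)[C@H](O[Si](C(C)C)(C(C)C)C(C)C)C2=C | intermediate
13 | methyl ketone (C9 acetyl) | CC(=O)[C@@H]1CC[C@@H]2C[C@@]1(C(=O)OCC[Si](C)(C)C)[C@H](O[Si](C(C)C)(C(C)C)C(C)C)C2=C | intermediate
14 | enol triflate of 13 | C=C(OS(=O)(=O)C(F)(F)F)[C@@H]1CC[C@@H]2C[C@@]1(C(=O)OCC[Si](C)(C)C)[C@H](O[Si](C(C)C)(C(C)C)C(C)C)C2=C | intermediate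
15 | vinylstannane | C=C([Sn](C)(C)C)[C@@H]1CC[C@@H]2C[C@@]1(C(=O)OCC[Si](C)(C)C)[C@H](O[Si](C(C)C)(C(C)C)C(C)C)C2=C | intermediate
16 | isobutyraldehyde | CC(C)C=O | starting material
17 | tert-butyl acrylate | C=CC(=O)OC(C)(C)C | starting material
18 | 1-(2-methylprop-1-en-1-yl)pyrrolidine | CC(C)=CN1CCCC1 | intermediate
19 | tert-butyl 4,4-dimethyl-5-oxopentanoate | CC(C)(C=O)CCC(=O)OC(C)(C)C | intermediate
20 | nitromethane | C[N+](=O)[O-] | starting material
21 | tert-butyl 5-hydroxy-4,4-dimethyl-6-nitrohexanoate (racemic) | CC(C)(CCC(=O)OC(C)(C)C)C(O)C[N+](=O)[O-] | intermediate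
22 | tert-butyl (E)-4,4-dimethyl-6-nitrohex-5-enoate | CC(C)(CCC(=O)OC(C)(C)C)/C=C/[N+](=O)[O-] | intermediate
23 | (E)-4,4-dimethyl-6-nitrohex-5-enoic acid | CC(C)(CCC(=O)O)/C=C/[N+](=O)[O-] | intermediate
24 | (E)-4,4-dimethyl-6-nitrohex-5-enoyl chloride | CC(C)(CCC(=O)Cl)/C=C/[N+](=O)[O-] | intermediate
25 | cascade precursor (2-acylallyl unit on C9, nitroalkene terminus, C8 silylethyl ester) | C=C(C(=O)CCC(C)(C)/C=C/[N+](=O)[O-])[C@@H]1CC[C@@H]2C[C@@]1(C(=O)OCC[Si](C)(C)C)[C@H](O[Si](C(C)C)(C(C)C)C(C)C)C2=C | intermediate
26 | tetrabutylammonium C7 carboxylate of 25 | C=C(C(=O)CCC(C)(C)/C=C/[N+](=O)[O-])[C@@H]1CC[C@@H]2C[C@@]1(C(=O)[O-])[C@H](O[Si](C(C)C)(C(C)C)C(C)C)C2=C.CCCC[N+](CCCC)(CCCC)CCCC | intermediate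
27 | tetrabutylammonium enolate of the 7,20-lactone (C10=C1–O−, ring A open) | [O-]C(CCC(C)(C)/C=C/[N+](=O)[O-])=C2COC(=O)[C@@]34C[C@@H](CC[C@@H]23)C(=C)[C@H]4O[Si](C(C)C)(C(C)C)C(C)C.CCCC[N+](CCCC)(CCCC)CCCC | intermediate
28 | tetrabutylammonium nitronate of the spirolactone ketone (ring A closed) | CC1(C)CCC(=O)[C@]2(COC(=O)[C@@]34C[C@@H](CC[C@@H]23)C(=C)[C@H]4O[Si](C(C)C)(C(C)C)C(C)C)[C@@H]1C=[N+]([O-])[O-].CCCC[N+](CCCC)(CCCC)CCCC | intermediate
29 | spirolactone keto aldehyde (15-OTIPS, 16-ene) | CC1(C)CCC(=O)[C@]2(COC(=O)[C@@]34C[C@@H](CC[C@@H]23)C(=C)[C@H]4O[Si](C(C)C)(C(C)C)C(C)C)[C@@H]1C=O | intermediate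
30 | ring A enone aldehyde (15-OTIPS, 16-ene) | CC1(C)C=CC(=O)[C@]2(COC(=O)[C@@]34C[C@@H](CC[C@@H]23)C(=C)[C@H]4O[Si](C(C)C)(C(C)C)C(C)C)[C@@H]1C=O | intermediate
31 | 15-hydroxy-16-ene enone aldehyde | CC1(C)C=CC(=O)[C@]2(COC(=O)[C@@]34C[C@@H](CC[C@@H]23)C(=C)[C@H]4O)[C@@H]1C=O | intermediate
32 | CNP0537841.1 | CC1(C)C=CC(=O)[C@]2(COC(=O)[C@@]34C[C@@H](CC[C@@H]23)[C@]2(CO2)[C@H]4O)[C@@H]1C=O | target

**Step count and risks**

Total step count: 20. Longest linear sequence: 15 steps (steps 1–10 and 16–20).

Steps most likely to fail:

1. Step 17 (proposed new method). What may go wrong: reversal of the oxa-Michael addition may outrun C–C bond formation, so that material is parked as the protonated lactone ketone. The exocyclic double bond may migrate into conjugation at C9 under base. Facial discrimination at C5 may be insufficient. The TIPS ether may be lost early. Fallback (known reactions, stepwise, with a neutral enol silane instead of the free enolate): it sets out from 25. Fluoride buffered with acetic acid frees the carboxylic acid F1. A catalytic amount of camphorsulfonic acid closes the lactone by intramolecular oxa-Michael addition to the C10–H lactone ketone F2. Equilibrating silylation (TMSOTf, Et3N) gives the tetrasubstituted trimethylsilyl enol ether F3. SnCl4 at −78 °C then triggers the intramolecular Mukaiyama–Michael addition to the nitroalkene, and hydrolytic work-up of the silyl nitronate (Nef) should give the keto aldehyde, so that the route is rejoined at 29.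

2. Step 16. What may go wrong: phosphine- or palladium-induced oligomerisation of the nitroalkene during the coupling, protodestannylation of the hindered α-branched vinylstannane, and polymerisation of the α-methylene ketone as it forms. Fallback (the acceptor is carried in latent form and released only after the palladium step): it sets out from 21 and 15. The nitro aldol 21 is acetylated (Ac2O, pyridine, 0 °C) to the β-acetoxy nitroalkane F4. Acidolysis gives the acid F5 and oxalyl chloride the acid chloride F6. Acyl Stille coupling with 15 gives the α-methylene ketone F7, from which triethylamine eliminates acetic acid (E1cB); the route is rejoined at 25.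

3. Step 18. What may go wrong: slow enolisation of the hindered C1 ketone, so that oxidative damage to the aldehyde or epimerisation at C5 competes on prolonged heating. Fallback (dehydrogenation by another mechanism and before the aldehyde exists): it sets out from 25. The cascade of step 17 is quenched with acetic acid instead of TiCl3, which should give the nitro ketone F8. TMSOTf/Et3N converts the ketone into the trimethylsilyl enol ether F9 (only C2 can enolise; the nitro group is silylated at the same time and freed again on work-up). Pd(OAc)2 effects the Saegusa–Ito oxidation to the nitro enone F10, and DBU followed by buffered TiCl3 (Nef reaction) gives the enone aldehyde; the route is rejoined at 30.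

**Further compounds**

F1 | step 17 | C7 carboxylic acid of 25 | C=C(C(=O)CCC(C)(C)/C=C/[N+](=O)[O-])[C@@H]1CC[C@@H]2C[C@@]1(C(O)=O)[C@H](O[Si](C(C)C)(C(C)C)C(C)C)C2=C
F2 | step 17 | 7,20-lactone ketone with C10–H (either C10 epimer), ring A open | O=C(CCC(C)(C)/C=C/[N+](=O)[O-])C2COC(=O)[C@@]34C[C@@H](CC[C@@H]23)C(=C)[C@H]4O[Si](C(C)C)(C(C)C)C(C)C
F3 | step 17 | trimethylsilyl enol ether of F2 (C10=C1–OSiMe3) | C[Si](C)(C)OC(CCC(C)(C)/C=C/[N+](=O)[O-])=C2COC(=O)[C@@]34C[C@@H](CC[C@@H]23)C(=C)[C@H]4O[Si](C(C)C)(C(C)C)C(C)C
F4 | step 16 | tert-butyl 5-acetoxy-4,4-dimethyl-6-nitrohexanoate (racemic) | CC(=O)OC(C[N+](=O)[O-])C(C)(C)CCC(=O)OC(C)(C)C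
F5 | step 16 | 5-acetoxy-4,4-dimethyl-6-nitrohexanoic acid (racemic) | CC(=O)OC(C[N+](=O)[O-])C(C)(C)CCC(=O)O
F6 | step 16 | 5-acetoxy-4,4-dimethyl-6-nitrohexanoyl chloride (racemic) | CC(=O)OC(C[N+](=O)[O-])C(C)(C)CCC(=O)Cl
F7 | step 16 | α-methylene ketone with β-acetoxy nitroalkane terminus (epimers at the acetoxy carbon) | C=C(C(=O)CCC(C)(C)C(OC(C)=O)C[N+](=O)[O-])[C@@H]1CC[C@@H]2C[C@@]1(C(=O)OCC[Si](C)(C)C)[C@H](O[Si](C(C)C)(C(C)C)C(C)C)C2=C
F8 | step 18 | spirolactone nitro ketone (C5–CH2NO2, 15-OTIPS, 16-ene) | CC1(C)CCC(=O)[C@]2(COC(=O)[C@@]34C[C@@H](CC[C@@H]23)C(=C)[C@H]4O[Si](C(C)C)(C(C)C)C(C)C)[C@@H]1C[N+](=O)[O-]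
F9 | step 18 | trimethylsilyl enol ether of F8 (C1=C2) | CC1(C)CC=C(O[Si](C)(C)C)[C@]2(COC(=O)[C@@]34C[C@@H](CC[C@@H]23)C(=C)[C@H]4O[Si](C(C)C)(C(C)C)C(C)C)[C@@H]1C[N+](=O)[O-]
F10 | step 18 | spirolactone nitro enone (2-en-1-one, C5–CH2NO2) | CC1(C)C=CC(=O)[C@]2(COC(=O)[C@@]34C[C@@H](CC[C@@H]23)C(=C)[C@H]4O[Si](C(C)C)(C(C)C)C(C)C)[C@@H]1C[N+](=O)[O-]
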